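**Retrosynthetic overview**
- Ring A of the flavone has six different positions (C4a, C5–OH, C6–H, C7–OH, C8–prenyl, C8a–O1). It is therefore built last, on a finished 6-aryl-4-pyranone (ring C carrying ring B), so that each ring-A atom is fixed by where it comes from.
- Key disconnection: C8–C8a (Wolff shift), C5–C6 and C7–C8 (ketene plus ynol ether), C4a–C5 (6π closure). This leads back to pyranonyl α-diazo ketone 16 and the C-silylated siloxyalkyne 20.
- 16 comes from pyranone ester 10 via Weinreb amide, homoprenyl Grignard addition and detrifluoroacetylative diazo transfer. 10 (ring C) comes from aryl methyl ketone 5 by two Claisen condensations and a neutral cyclodehydration.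
- Ring B is bought as 4-hydroxyacetophenone; its two prenyl groups enter by twofold Stille coupling on the MOM-protected dibromide. Ring order: B (given), C (step 5), A (step 10).
- Endgame: acid removes the MOM group and the C6 silyl cap, then fluoride removes the 7-O-silyl group.

Key step: step 10

Remark: the ynol ether is used as its C-trimethylsilyl derivative 20, because acetylide oxidation/O-silylation needs a substituted acetylide and no dependable preparation of the uncapped siloxyethyne is known to me; the cap ends at C6 and is lost by ipso-protonation in step 11. Ar = 4-(methoxymethoxy)-3,5-bis(3-methylbut-2-en-1-yl)phenyl.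

**Route**

Step 1
Reactants: 1 4-hydroxyacetophenone
Product: 2 3,5-dibromo-4-hydroxyacetophenone
Conditions: Br2 (2.1 equiv), NaOAc, AcOH, 25 °C
Reagents that add atoms: bromine, BrBr
Why: Electrophilic aromatic bromination, in which the phenol directs both bromines ortho (para is blocked by the acetyl group) and the acetate buffer suppresses α-bromination of the ketone.

Step 2
Reactants: 2 3,5-dibromo-4-hydroxyacetophenone
Product: 3 1-[3,5-dibromo-4-(methoxymethoxy)phenyl]ethan-1-one
Conditions: MOMCl, i-Pr2NEt, CH2Cl2, 0 → 25 °C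
Reagents that add atoms: chloromethyl methyl ether, COCCl
Why: O-alkylation of the acidic dibromophenol gives the MOM acetal, which is inert to all the basic, organometallic and photochemical steps that follow.

Step 3
Reactants: 3 1-[3,5-dibromo-4-(methoxymethoxy)phenyl]ethan-1-one; 4 tributyl(3-methylbut-2-en-1-yl)stannane (2.5 equiv)
Product: 5 1-[4-(methoxymethoxy)-3,5-bis(3-methylbut-2-en-1-yl)phenyl]ethan-1-one (Ar–CO–CH3)
Conditions: Pd(PPh3)4 (cat.), DMF, 100 °C
Reagents that add atoms: none
Why: Twofold Stille coupling, in which oxidative addition of zerovalent palladium to the C–Br bonds is helped by the para acetyl group and reductive elimination at the unsubstituted allyl terminus gives the linear prenyl groups under neutral conditions that spare the methyl ketone.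

Step 4
Reactants: 5 Ar–CO–CH3; 6 ethyl acetate
Product: 7 1-Ar-butane-1,3-dione
Conditions: NaH, EtOAc (excess), THF, 0 → 60 °C; aq NH4Cl
Reagents that add atoms: none
Why: Crossed Claisen condensation of the ketone enolate with ethyl acetate, driven by deprotonation of the β-diketone that forms.

Step 5
Reactants: 7 1-Ar-butane-1,3-dione; 8 diethyl oxalate
Product: 10 ethyl 6-Ar-4-oxo-4H-pyran-2-carboxylate, via triketo ester 9 (not isolated)
Conditions: (CO2Et)2, NaOEt, EtOH/THF, 0 → 25 °C; AcOH; crude, then PPh3, CCl4, Et3N, MeCN, 25 °C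
Reagents that add atoms: none
Why: Claisen condensation at the methyl terminus (the only mode that ends in a doubly stabilised dianion) followed by Appel-type cyclodehydration, in which one enol oxygen is activated as an oxyphosphonium and displaced by the other, closes the 4-pyranone under buffered neutral conditions that spare the MOM acetal and the prenyl groups, which hot mineral acid would not.

Step 6
Reactants: 10 ethyl 6-Ar-4-oxo-4H-pyran-2-carboxylate
Product: 11 N-methoxy-N-methyl-6-Ar-4-oxo-4H-pyran-2-carboxamide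
Conditions: MeNH(OMe)·HCl, i-PrMgCl, THF, −20 °C
Reagents that add atoms: N,O-dimethylhydroxylamine hydrochloride, CNOC.Cl
Why: Ester aminolysis by the magnesium amide (Weinreb amide formation), in which the ester on the electron-poor pyranone is activated enough to react at −20 °C before the ring is attacked.

Step 7
Reactants: 11 N-methoxy-N-methyl-6-Ar-4-oxo-4H-pyran-2-carboxamide; 12 5-bromo-2-methylpent-2-ene
Product: 14 2-(5-methylhex-4-enoyl)-6-Ar-4H-pyran-4-one, via (4-methylpent-3-enyl)magnesium bromide 13 (not isolated)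
Conditions: 12, Mg, THF, 25 °C; then 11, THF, −78 → −40 °C; aq NH4Cl
Reagents that add atoms: none
Why: Weinreb ketone synthesis, in which the chelated tetrahedral adduct holds until work-up so that addition stops at the ketone, and at −78 °C the amide should react faster than the cross-conjugated pyranone carbonyl.

Step 8
Reactants: 14 2-(5-methylhex-4-enoyl)-6-Ar-4H-pyran-4-one
Product: 16 2-(2-diazo-5-methylhex-4-enoyl)-6-Ar-4H-pyran-4-one, via α-trifluoroacetyl ketone 15 (not isolated)
Conditions: LiHMDS, THF, −78 °C; CF3CO2CH2CF3; then MsN3, Et3N, H2O, MeCN, 25 °C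
Reagents that add atoms: methanesulfonyl azide, CS(=O)(=O)N=[N+]=[N-]; 2,2,2-trifluoroethyl trifluoroacetate, O=C(OCC(F)(F)F)C(F)(F)F (its trifluoroacetyl group stays only in intermediate 15)
Why: Detrifluoroacetylative diazo transfer, in which C-trifluoroacetylation of the kinetic enolate activates the single α-methylene for transfer from the sulfonyl azide and retro-Claisen loss of the trifluoroacetyl group releases the α-diazo ketone.

Step 9
Reactants: 17 ethynyltrimethylsilane
Product: 20 1-(triisopropylsiloxy)-2-(trimethylsilyl)ethyne, via lithium (trimethylsilyl)acetylide 18 (not isolated), via lithium (trimethylsilyl)ynolate 19 (not isolated)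
Conditions: n-BuLi, THF, −78 °C; t-BuOOLi (from t-BuOOH, LiHMDS), −78 → 0 °C; TIPSOTf, −78 → 0 °C
Reagents that add atoms: tert-butyl hydroperoxide, CC(C)(C)OO; triisopropylsilyl trifluoromethanesulfonate, CC(C)[Si](OS(=O)(=O)C(F)(F)F)(C(C)C)C(C)C
Why: Oxidation of the lithium acetylide by the lithium peroxide gives the ynolate, and the bulky silyl triflate should silylate it on oxygen, the standard route to siloxyalkynes.

Step 10
Reactants: 16 2-(2-diazo-5-methylhex-4-enoyl)-6-Ar-4H-pyran-4-one; 20 1-(triisopropylsiloxy)-2-(trimethylsilyl)ethyne (3 equiv)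
Product: 25 5-hydroxy-2-Ar-8-(3-methylbut-2-en-1-yl)-7-(triisopropylsiloxy)-6-(trimethylsilyl)-4H-chromen-4-one, via ketene 21 (not isolated), via cyclobutenone 22 (not isolated), via dienylketene 23 (not isolated), via cyclohexadienone 24 (not isolated)
Conditions: hν (405 nm LED), PhMe, 25 °C; then 110 °C
Reagents that add atoms: none
Why: Light of 405 nm is chosen to excite the diazo ketone and not the aryl pyranone, so that nitrogen loss with 1,2-shift of the pyranonyl group (Wolff rearrangement, forming C8–C8a) gives ketene 21, whose terminal carbon carries the prenyl group and the pyranone. The silyl-bearing alkyne carbon attacks the ketene carbonyl carbon and the (2+2) cycloaddition gives cyclobutenone 22 (C5–C6 and C7–C8); heating opens it by conrotatory 4π electrocyclic reaction to dienylketene 23, and thermal disrotatory 6π electrocyclisation onto pyranone C3 (C4a–C5) closes ring A as dienone 24, which enolises to the chelated 5-phenol. The old ketone carbon becomes C5, the diazo carbon C8, and the alkyne carbons C6 and C7. The closest known reaction is the Danheiser benzannulation of aryl, heteroaryl and alkenyl α-diazo ketones with siloxyalkynes; no stereocentre is formed. The step needs the regiochemistry of the (2+2) addition, which the oxygen lone pair and the β-silicon effect secure by making the silylated carbon the nucleophile. It also needs the E-dienylketene, which is reached because ring opening is reversible and only this isomer is drained by closure, and closure has one site only because the other neighbour of the pyranone carbon is O1.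

Step 11
Reactants: 25 5-hydroxy-2-Ar-8-(3-methylbut-2-en-1-yl)-7-(triisopropylsiloxy)-6-(trimethylsilyl)-4H-chromen-4-one
Product: 26 5-hydroxy-2-[4-hydroxy-3,5-bis(3-methylbut-2-en-1-yl)phenyl]-8-(3-methylbut-2-en-1-yl)-7-(triisopropylsiloxy)-4H-chromen-4-one
Conditions: 3 M aq HCl, MeOH/THF, 25 → 40 °C
Reagents that add atoms: none
Why: Acid-catalysed acetal methanolysis frees the 4'-hydroxyl and ipso-protonation at C6, activated by O5, O7 and O1, removes the trimethylsilyl group (protodesilylation), while the hindered aryl triisopropylsilyl ether should survive and keep O7 from adding to the C8 prenyl group.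

Step 12
Reactants: 26 5-hydroxy-2-[4-hydroxy-3,5-bis(3-methylbut-2-en-1-yl)phenyl]-8-(3-methylbut-2-en-1-yl)-7-(triisopropylsiloxy)-4H-chromen-4-one
Product: 27 Epimedonin L
Conditions: TBAF, AcOH, THF, 0 °C
Reagents that add atoms: none
Why: Fluoride cleavage of the aryl silyl ether, buffered with acetic acid so that the polyphenol is not held under basic conditions.

**Compound list**

1 | 4-hydroxyacetophenone | CC(=O)c1ccc(O)cc1 | starting material
2 | 3,5-dibromo-4-hydroxyacetophenone | CC(=O)c1cc(Br)c(O)c(Br)c1 | intermediate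
3 | 1-[3,5-dibromo-4-(methoxymethoxy)phenyl]ethan-1-one | CC(=O)c1cc(Br)c(OCOC)c(Br)c1 | intermediate
4 | tributyl(3-methylbut-2-en-1-yl)stannane | CCCC[Sn](CCCC)(CCCC)CC=C(C)C | starting material
5 | 1-[4-(methoxymethoxy)-3,5-bis(3-methylbut-2-en-1-yl)phenyl]ethan-1-one | CC(=O)c1cc(CC=C(C)C)c(OCOC)c(CC=C(C)C)c1 | intermediate
6 | ethyl acetate | CCOC(C)=O | starting material
7 | 1-[4-(methoxymethoxy)-3,5-bis(3-methylbut-2-en-1-yl)phenyl]butane-1,3-dione | CC(=O)CC(=O)c1cc(CC=C(C)C)c(OCOC)c(CC=C(C)C)c1 | intermediate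
8 | diethyl oxalate | CCOC(=O)C(=O)OCC | starting material
9 | ethyl 6-[4-(methoxymethoxy)-3,5-bis(3-methylbut-2-en-1-yl)phenyl]-2,4,6-trioxohexanoate | CCOC(=O)C(=O)CC(=O)CC(=O)c1cc(CC=C(C)C)c(OCOC)c(CC=C(C)C)c1 | intermediate (not isolated)
10 | ethyl 6-[4-(methoxymethoxy)-3,5-bis(3-methylbut-2-en-1-yl)phenyl]-4-oxo-4H-pyran-2-carboxylate | CCOC(=O)c1cc(=O)cc(-c2cc(CC=C(C)C)c(OCOC)c(CC=C(C)C)c2)o1 | intermediate
11 | N-methoxy-N-methyl-6-[4-(methoxymethoxy)-3,5-bis(3-methylbut-2-en-1-yl)phenyl]-4-oxo-4H-pyran-2-carboxamide | CON(C)C(=O)c1cc(=O)cc(-c2cc(CC=C(C)C)c(OCOC)c(CC=C(C)C)c2)o1 | intermediate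
12 | 5-bromo-2-methylpent-2-ene | CC(C)=CCCBr | starting material
13 | (4-methylpent-3-enyl)magnesium bromide | CC(C)=CCC[Mg]Br | intermediate (not isolated)
14 | 2-(5-methylhex-4-enoyl)-6-[4-(methoxymethoxy)-3,5-bis(3-methylbut-2-en-1-yl)phenyl]-4H-pyran-4-one | CC(C)=CCCC(=O)c1cc(=O)cc(-c2cc(CC=C(C)C)c(OCOC)c(CC=C(C)C)c2)o1 | intermediate
15 | 2-[5-methyl-2-(trifluoroacetyl)hex-4-enoyl]-6-[4-(methoxymethoxy)-3,5-bis(3-methylbut-2-en-1-yl)phenyl]-4H-pyran-4-one (racemic, enolised) | CC(C)=CCC(C(=O)C(F)(F)F)C(=O)c1cc(=O)cc(-c2cc(CC=C(C)C)c(OCOC)c(CC=C(C)C)c2)o1 | intermediate (not isolated)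
16 | 2-(2-diazo-5-methylhex-4-enoyl)-6-[4-(methoxymethoxy)-3,5-bis(3-methylbut-2-en-1-yl)phenyl]-4H-pyran-4-one | CC(C)=CCC(=[N+]=[N-])C(=O)c1cc(=O)cc(-c2cc(CC=C(C)C)c(OCOC)c(CC=C(C)C)c2)o1 | intermediate
17 | ethynyltrimethylsilane | C#C[Si](C)(C)C | starting material
18 | lithium (trimethylsilyl)acetylide | [Li]C#C[Si](C)(C)C | intermediate (not isolated)
19 | lithium 2-(trimethylsilyl)ethynolate | [Li]OC#C[Si](C)(C)C | intermediate (not isolated)
20 | 1-(triisopropylsiloxy)-2-(trimethylsilyl)ethyne | C[Si](C)(C)C#CO[Si](C(C)C)(C(C)C)C(C)C | intermediate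
21 | 5-methyl-2-{6-[4-(methoxymethoxy)-3,5-bis(3-methylbut-2-en-1-yl)phenyl]-4-oxo-4H-pyran-2-yl}hexa-1,4-dien-1-one (ketene) | CC(C)=CCC(=C=O)c1cc(=O)cc(-c2cc(CC=C(C)C)c(OCOC)c(CC=C(C)C)c2)o1 | intermediate (not isolated)
22 | 4-(3-methylbut-2-en-1-yl)-4-{6-[4-(methoxymethoxy)-3,5-bis(3-methylbut-2-en-1-yl)phenyl]-4-oxo-4H-pyran-2-yl}-3-(triisopropylsiloxy)-2-(trimethylsilyl)cyclobut-2-en-1-one (racemic) | CC(C)=CCC1(c2cc(=O)cc(-c3cc(CC=C(C)C)c(OCOC)c(CC=C(C)C)c3)o2)C(=O)C([Si](C)(C)C)=C1O[Si](C(C)C)(C(C)C)C(C)C | intermediate (not isolated)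
23 | (3E)-7-methyl-4-{6-[4-(methoxymethoxy)-3,5-bis(3-methylbut-2-en-1-yl)phenyl]-4-oxo-4H-pyran-2-yl}-3-(triisopropylsiloxy)-2-(trimethylsilyl)octa-1,3,6-trien-1-one (pyranonyl cis to the ketenyl carbon) | CC(C)=CC/C(c1cc(=O)cc(-c2cc(CC=C(C)C)c(OCOC)c(CC=C(C)C)c2)o1)=C(\O[Si](C(C)C)(C(C)C)C(C)C)C(=C=O)[Si](C)(C)C | intermediate (not isolated)
24 | 2-[4-(methoxymethoxy)-3,5-bis(3-methylbut-2-en-1-yl)phenyl]-8-(3-methylbut-2-en-1-yl)-7-(triisopropylsiloxy)-6-(trimethylsilyl)-4aH-chromene-4,5-dione (racemic) | O=C1C([Si](C)(C)C)=C(O[Si](C(C)C)(C(C)C)C(C)C)C(CC=C(C)C)=C2OC(c3cc(CC=C(C)C)c(OCOC)c(CC=C(C)C)c3)=CC(=O)C12 | intermediate (not isolated)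
25 | 5-hydroxy-2-[4-(methoxymethoxy)-3,5-bis(3-methylbut-2-en-1-yl)phenyl]-8-(3-methylbut-2-en-1-yl)-7-(triisopropylsiloxy)-6-(trimethylsilyl)-4H-chromen-4-one | CC(C)=CCc1cc(-c2cc(=O)c3c(O)c([Si](C)(C)C)c(O[Si](C(C)C)(C(C)C)C(C)C)c(CC=C(C)C)c3o2)cc(CC=C(C)C)c1OCOC | intermediate
26 | 5-hydroxy-2-[4-hydroxy-3,5-bis(3-methylbut-2-en-1-yl)phenyl]-8-(3-methylbut-2-en-1-yl)-7-(triisopropylsiloxy)-4H-chromen-4-one | CC(C)=CCc1cc(-c2cc(=O)c3c(O)cc(O[Si](C(C)C)(C(C)C)C(C)C)c(CC=C(C)C)c3o2)cc(CC=C(C)C)c1O | intermediate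
27 | Epimedonin L, 5,7-dihydroxy-2-[4-hydroxy-3,5-bis(3-methylbut-2-en-1-yl)phenyl]-8-(3-methylbut-2-en-1-yl)-4H-chromen-4-one | CC(C)=CCc1cc(-c2cc(=O)c3c(O)cc(O)c(CC=C(C)C)c3o2)cc(CC=C(C)C)c1O | target

**Step count and risks**

Total step count: 12. Longest linear sequence: 11 steps (steps 1–8, then 10–12); the alkyne 20 is a one-step branch (step 9).

Steps most likely to fail:

1. Step 10. The excited diazo ketone may lose nitrogen to a free carbene that undergoes 1,2-hydride shift from the prenyl methylene instead of the Wolff shift, or light absorbed by the pyranone may degrade the substrate, so the ketene is not formed cleanly. Fallback (ketene by dehydrochlorination, with no light and no carbene): it sets out from diketone 7 and rejoins the route at ketene 21.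
   - The dianion of 7 (LDA, THF) is acetylated at its methyl terminus with N-methoxy-N-methylacetamide to 1-Ar-hexane-1,3,5-trione F1.
   - PPh3/CCl4/Et3N cyclodehydrates this to 2-methyl-6-Ar-4H-pyran-4-one F2.
   - Deprotonation of the methyl group (LiHMDS, −78 °C) and alkylation with prenyl bromide give 2-(4-methylpent-3-enyl)-6-Ar-4H-pyran-4-one F3.
   - A second deprotonation at the ring-bound methylene (LDA) and carbon dioxide give 5-methyl-2-(6-Ar-4-oxo-4H-pyran-2-yl)hex-4-enoic acid F4.
   - 1-Chloro-N,N,2-trimethylprop-1-en-1-amine converts it under neutral conditions to 5-methyl-2-(6-Ar-4-oxo-4H-pyran-2-yl)hex-4-enoyl chloride F5.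
   - Triethylamine in toluene with alkyne 20 present gives ketene 21, which goes on to 25 on heating as in step 10.

2. Step 7. The Grignard reagent may add to the pyranone carbonyl or to the ring carbons in conjugate fashion instead of to the amide. Fallback (acyl Negishi coupling with a zinc reagent that does not touch the pyranone): it sets out from ester 10 and returns at ketone 14.
   - Saponification (LiOH, THF/H2O, 0 °C) gives 6-Ar-4-oxo-4H-pyran-2-carboxylic acid F6.
   - 1-Chloro-N,N,2-trimethylprop-1-en-1-amine gives 6-Ar-4-oxo-4H-pyran-2-carbonyl chloride F7.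
   - Pd(PPh3)4-catalysed coupling with (4-methylpent-3-enyl)zinc bromide F8 (from 12, Zn dust, LiCl, THF) gives 14.

3. Step 11. Once the 4'-hydroxyl is free, protonation of a flanking prenyl double bond and capture of the tertiary cation by the phenol oxygen (chroman formation), or addition of HCl or methanol across the double bonds, may compete with acetal cleavage. Fallback (no protic acid, and no free phenol beside a prenyl group until the last operation): it sets out from 25 and returns at target 27.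
   - Triethylsilyl triflate and 2,2'-bipyridyl in CH2Cl2 at 0 °C exchange the aryl MOM ether directly for the silyl ether, giving 5-hydroxy-8-(3-methylbut-2-en-1-yl)-2-[3,5-bis(3-methylbut-2-en-1-yl)-4-(triethylsiloxy)phenyl]-7-(triisopropylsiloxy)-6-(trimethylsilyl)-4H-chromen-4-one F9. The chelated 5-hydroxyl is expected to stay free or to lose any silyl group on work-up.
   - Buffered fluoride (TBAF, AcOH, wet THF) then removes both O-silyl groups and, through the keto tautomer of the phloroglucinol-type ring A, should also remove the C6 silyl group, giving 27.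

**Further compounds**

F1 | step 10 | 1-[4-(methoxymethoxy)-3,5-bis(3-methylbut-2-en-1-yl)phenyl]hexane-1,3,5-trione | CC(=O)CC(=O)CC(=O)c1cc(CC=C(C)C)c(OCOC)c(CC=C(C)C)c1
F2 | step 10 | 2-methyl-6-[4-(methoxymethoxy)-3,5-bis(3-methylbut-2-en-1-yl)phenyl]-4H-pyran-4-one | Cc1cc(=O)cc(-c2cc(CC=C(C)C)c(OCOC)c(CC=C(C)C)c2)o1
F3 | step 10 | 2-(4-methylpent-3-enyl)-6-[4-(methoxymethoxy)-3,5-bis(3-methylbut-2-en-1-yl)phenyl]-4H-pyran-4-one | CC(C)=CCCc1cc(=O)cc(-c2cc(CC=C(C)C)c(OCOC)c(CC=C(C)C)c2)o1
F4 | step 10 | 5-methyl-2-{6-[4-(methoxymethoxy)-3,5-bis(3-methylbut-2-en-1-yl)phenyl]-4-oxo-4H-pyran-2-yl}hex-4-enoic acid (racemic) | CC(C)=CCC(C(=O)O)c1cc(=O)cc(-c2cc(CC=C(C)C)c(OCOC)c(CC=C(C)C)c2)o1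
F5 | step 10 | 5-methyl-2-{6-[4-(methoxymethoxy)-3,5-bis(3-methylbut-2-en-1-yl)phenyl]-4-oxo-4H-pyran-2-yl}hex-4-enoyl chloride (racemic) | CC(C)=CCC(C(=O)Cl)c1cc(=O)cc(-c2cc(CC=C(C)C)c(OCOC)c(CC=C(C)C)c2)o1
F6 | step 7 | 6-[4-(methoxymethoxy)-3,5-bis(3-methylbut-2-en-1-yl)phenyl]-4-oxo-4H-pyran-2-carboxylic acid | OC(=O)c1cc(=O)cc(-c2cc(CC=C(C)C)c(OCOC)c(CC=C(C)C)c2)o1
F7 | step 7 | 6-[4-(methoxymethoxy)-3,5-bis(3-methylbut-2-en-1-yl)phenyl]-4-oxo-4H-pyran-2-carbonyl chloride | ClC(=O)c1cc(=O)cc(-c2cc(CC=C(C)C)c(OCOC)c(CC=C(C)C)c2)o1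
F8 | step 7 | (4-methylpent-3-enyl)zinc bromide | CC(C)=CCC[Zn]Br
F9 | step 11 | 5-hydroxy-8-(3-methylbut-2-en-1-yl)-2-[3,5-bis(3-methylbut-2-en-1-yl)-4-(triethylsiloxy)phenyl]-7-(triisopropylsiloxy)-6-(trimethylsilyl)-4H-chromen-4-one | CC(C)=CCc1cc(-c2cc(=O)c3c(O)c([Si](C)(C)C)c(O[Si](C(C)C)(C(C)C)C(C)C)c(CC=C(C)C)c3o2)cc(CC=C(C)C)c1O[Si](CC)(CC)CC
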